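## Retrosynthetic overview

1. The strategy rests on the bicyclo[3.3.1] ketal core. In flavan numbering, C2–H and the C4 hemiketal carbon are linked through the C3 methylene, and the ring B 2'-oxygen can reach C4 only on the face where the C2–aryl bond sits. C4 therefore follows C2, and a flat, achiral flavone needs a single enantioselective hydride delivery to C2.
2. Target 22 ⇐ C4–O2' hemiketal closure of (2R)-2',6'-dihydroxyflavanone 21 ⇐ asymmetric copper hydride 1,4-reduction and desilylation of bis-silyl flavone 18.
3. Flavone 18 (pyranone ring C) ⇐ palladium-catalysed carbonylative Sonogashira coupling and 6-endo closure of iodoaryl acetate 10, CO and arylacetylene 15.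
4. 10 ⇐ chromenol 8 ⇐ symmetric 2-prenyl-5-methoxyresorcinol 6 + prenal; 6 ⇐ 5-methoxyresorcinol by MOM-directed lithiation and prenylation; 15 ⇐ 2,6-dihydroxybenzaldehyde by silylation and Corey–Fuchs homologation.
5. Ring order: ring A (bought) → 2,2-dimethylpyran ring → pyranone ring C → bridging ketal ring, closed last together with both stereocentres.

Key step: step 11

Numbering remark: flavonoid numbering is used for 16–22 (O1, C2, C3, C4, ring A C4a–C8a, ring B C1'–C6'). The target is (2R,4R) in this numbering.

Assumption 1: the (R)-bisphosphine is taken to deliver hydride to the Si face of C2 (priorities O1 > C1' > C3), which gives 2R. The sense is to be checked on small scale and the (S)-ligand used instead if the 2S series forms; nothing else changes.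

Assumption 2: the bridged hemiketal is taken to be the preferred tautomer of the 5-O-methyl-2',6'-dihydroxyflavanone, so the closure needs no separate reagent.

## Route

Step 1
Reactants: 1 5-methoxyresorcinol
Product: 2 1-methoxy-3,5-bis(methoxymethoxy)benzene
Conditions: MOMCl, i-Pr2NEt, CH2Cl2, 0 °C → rt
Reagents that add atoms: chloromethyl methyl ether (COCCl)
Why: Williamson-type O-alkylation of both phenols gives the bis-acetal, whose two MOM groups act as cooperating directing groups in step 2.

Step 2
Reactants: 2 1-methoxy-3,5-bis(methoxymethoxy)benzene; 3 prenyl bromide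
Product: 5 5-methoxy-1,3-bis(methoxymethoxy)-2-(3-methylbut-2-en-1-yl)benzene, via aryllithium 4 (not isolated)
Conditions: n-BuLi, TMEDA, THF, 0 °C; then CuI (10 mol %), 3, −78 °C → rt
Reagents that add atoms: none
Why: Directed ortho-metalation should occur at the carbon flanked by both MOM ethers (doubly chelated, favoured over the OMe/OMOM-flanked sites), and copper-catalysed allylic substitution at the primary carbon of prenyl bromide installs the linear prenyl group.

Step 3
Reactants: 5 5-methoxy-1,3-bis(methoxymethoxy)-2-(3-methylbut-2-en-1-yl)benzene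
Product: 6 5-methoxy-2-(3-methylbut-2-en-1-yl)benzene-1,3-diol
Conditions: 3 M aq. HCl, MeOH, 40 °C, stopped at full conversion
Reagents that add atoms: none
Why: Acid-catalysed acetal methanolysis frees both phenols, and short, mild heating keeps the competing acid-catalysed cyclisation of the prenyl group onto a neighbouring phenol (chroman formation) slow.

Step 4
Reactants: 6 5-methoxy-2-(3-methylbut-2-en-1-yl)benzene-1,3-diol; 7 3-methylbut-2-enal
Product: 8 5-methoxy-2,2-dimethyl-8-(3-methylbut-2-en-1-yl)-2H-chromen-7-ol
Conditions: ethylenediammonium diacetate (10 mol %), toluene, reflux, 1.0 equiv of 7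
Reagents that add atoms: none
Why: Amine-salt-catalysed Knoevenagel-type condensation at the ring carbon ortho to a phenol followed by oxa-6π electrocyclisation builds the 2,2-dimethylpyran; 6 is symmetric, so only one mono-chromene can form, and limiting the aldehyde holds back a second annulation.

Step 5
Reactants: 8 5-methoxy-2,2-dimethyl-8-(3-methylbut-2-en-1-yl)-2H-chromen-7-ol
Product: 9 6-iodo-5-methoxy-2,2-dimethyl-8-(3-methylbut-2-en-1-yl)-2H-chromen-7-ol
Conditions: NIS (1.0 equiv), DMF, −20 °C, dark
Reagents that add atoms: N-iodosuccinimide (O=C1CCC(=O)N1I)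
Why: Electrophilic aromatic iodination at the only free ring position, which is ortho to the phenol, ortho to OMe and para to the pyran oxygen and should therefore react well before the prenyl or chromene alkene at low temperature without acid.

Step 6
Reactants: 9 6-iodo-5-methoxy-2,2-dimethyl-8-(3-methylbut-2-en-1-yl)-2H-chromen-7-ol
Product: 10 6-iodo-5-methoxy-2,2-dimethyl-8-(3-methylbut-2-en-1-yl)-2H-chromen-7-yl acetate
Conditions: Ac2O, pyridine, DMAP (cat.), CH2Cl2, rt
Reagents that add atoms: acetic anhydride (CC(=O)OC(C)=O)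
Why: DMAP-catalysed O-acylation masks the phenol as the acetate, which the mild carbonylative annulation of step 10 uses as a latent phenoxide.

Step 7
Reactants: 11 2,6-dihydroxybenzaldehyde
Product: 12 2,6-bis(tert-butyldimethylsilyloxy)benzaldehyde
Conditions: TBSCl, imidazole, DMF, rt
Reagents that add atoms: tert-butyldimethylsilyl chloride (CC(C)(C)[Si](C)(C)Cl)
Why: Imidazole-promoted O-silylation protects both phenols as fluoride-labile silyl ethers that tolerate the organolithium, amine and hydrosilane conditions ahead.

Step 8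
Reactants: 12 2,6-bis(tert-butyldimethylsilyloxy)benzaldehyde
Product: 13 2-(2,2-dibromoethenyl)-1,3-bis(tert-butyldimethylsilyloxy)benzene
Conditions: CBr4, PPh3, Et3N, CH2Cl2, 0 °C
Reagents that add atoms: carbon tetrabromide (BrC(Br)(Br)Br)
Why: First stage of the Corey–Fuchs reaction (Wittig olefination with the dibromomethylene ylide made in situ), which accepts 2,6-disubstituted benzaldehydes; the amine buffer shields the aryl silyl ethers from HBr.

Step 9
Reactants: 13 2-(2,2-dibromoethenyl)-1,3-bis(tert-butyldimethylsilyloxy)benzene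
Product: 15 2-ethynyl-1,3-bis(tert-butyldimethylsilyloxy)benzene, via lithium acetylide 14 (not isolated)
Conditions: n-BuLi (2.2 equiv), THF, −78 °C; aq. NH4Cl
Reagents that add atoms: none
Why: Second stage of the Corey–Fuchs reaction: bromine–lithium exchange, Fritsch–Buttenberg–Wiechell rearrangement and deprotonation give the lithium acetylide, which is protonated on quench; the silyl ethers are not exposed to protic base.

Step 10
Reactants: 10 6-iodo-5-methoxy-2,2-dimethyl-8-(3-methylbut-2-en-1-yl)-2H-chromen-7-yl acetate; 15 2-ethynyl-1,3-bis(tert-butyldimethylsilyloxy)benzene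
Product: 18 8-[2,6-bis(tert-butyldimethylsilyloxy)phenyl]-5-methoxy-2,2-dimethyl-10-(3-methylbut-2-en-1-yl)-2H,6H-pyrano[3,2-g]chromen-6-one (the bis-silyl flavone), via acetoxy ynone 16 (not isolated), via hydroxy ynone 17 (not isolated)
Conditions: CO (1 atm), PdCl2(PPh3)2 (5 mol %), dppp (5 mol %), thiourea (5 mol %), Et2NH, DBU, 40 °C
Reagents that add atoms: carbon monoxide ([C-]#[O+])
Why: Copper-free carbonylative Sonogashira coupling (oxidative addition of the aryl iodide to zerovalent palladium, CO insertion, alkynylation, reductive elimination) gives the ynone; diethylamine then cleaves the acetate and the phenoxide closes 6-endo-dig (oxa-Michael) to the pyranone, the secondary-amine medium being the established way to steer this closure to the flavone and away from the aurone.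

Step 11
Reactants: 18 bis-silyl flavone
Product: 22 target CNP0170313.2 (the 2R,4R bridged hemiketal), via enol silane 19 (not isolated), via silylated flavanone 20 (not isolated), via dihydroxyflavanone 21 (not isolated)
Conditions: Cu(OAc)2·H2O (5 mol %), (R)-DTBM-SEGPHOS (5.5 mol %), (EtO)2MeSiH (3 equiv), toluene, 0 °C → rt; then TBAF/AcOH (1:1), THF, 0 °C → rt
Reagents that add atoms: none
Why: The bisphosphine-ligated copper hydride formed from Cu(OAc)2 and the silane adds hydride to C2 of the vinylogous ester (1,4-hydrocupration), and the copper enolate is silylated by the hydrosilane (σ-bond metathesis), which regenerates the hydride and holds the product as enol silane 19, inert to further reduction. Acetic-acid-buffered fluoride then cleaves the enol silane (C3 protonation gives the C4 ketone of 20) and both aryl silyl ethers, and either of the two equivalent hydroxyls of 21 adds to the C4 carbonyl in a 6-exo-trig closure that forms the bridging six-membered ketal ring (O2'–C2'–C1'–C2–C3–C4). The closest known reaction type is the copper hydride-catalysed asymmetric conjugate reduction of β-aryl cyclic enones and chromones, followed by ordinary fluoride desilylation and spontaneous hemiketalisation. C2 (R) is set by the chiral ligand through hydride delivery to the Si face, and C4 (R) is set by the substrate, because the C3 bridge lets the ring B oxygen reach C4 only from the face on which the C2–aryl bond is axial. The step needs 1,4- over 1,2-reduction and must spare the prenyl and chromene alkenes; the polarised enone is the only good acceptor for the soft copper hydride, and the unpolarised alkenes should not insert at this temperature without a proton source. It must also keep the C2 configuration against retro-oxa-Michael ring opening, which the acetic acid buffer and the masking of the ketone as the hemiketal are meant to prevent.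

## Compound list

1 | 5-methoxyresorcinol | COc1cc(O)cc(O)c1 | starting material
2 | 1-methoxy-3,5-bis(methoxymethoxy)benzene | COCOc1cc(OC)cc(OCOC)c1 | intermediate
3 | prenyl bromide (1-bromo-3-methylbut-2-ene) | CC(C)=CCBr | starting material
4 | [4-methoxy-2,6-bis(methoxymethoxy)phenyl]lithium | [Li]c1c(OCOC)cc(OC)cc1OCOC | intermediate
5 | 5-methoxy-1,3-bis(methoxymethoxy)-2-(3-methylbut-2-en-1-yl)benzene | COCOc1cc(OC)cc(OCOC)c1CC=C(C)C | intermediate
6 | 5-methoxy-2-(3-methylbut-2-en-1-yl)benzene-1,3-diol | COc1cc(O)c(CC=C(C)C)c(O)c1 | intermediate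
7 | 3-methylbut-2-enal | CC(C)=CC=O | starting material
8 | 5-methoxy-2,2-dimethyl-8-(3-methylbut-2-en-1-yl)-2H-chromen-7-ol | COc1cc(O)c(CC=C(C)C)c2OC(C)(C)C=Cc12 | intermediate
9 | 6-iodo-5-methoxy-2,2-dimethyl-8-(3-methylbut-2-en-1-yl)-2H-chromen-7-ol | COc1c(I)c(O)c(CC=C(C)C)c2OC(C)(C)C=Cc12 | intermediate
10 | 6-iodo-5-methoxy-2,2-dimethyl-8-(3-methylbut-2-en-1-yl)-2H-chromen-7-yl acetate | COc1c(I)c(OC(C)=O)c(CC=C(C)C)c2OC(C)(C)C=Cc12 | intermediate
11 | 2,6-dihydroxybenzaldehyde | O=Cc1c(O)cccc1O | starting material
12 | 2,6-bis(tert-butyldimethylsilyloxy)benzaldehyde | O=Cc1c(O[Si](C)(C)C(C)(C)C)cccc1O[Si](C)(C)C(C)(C)C | intermediate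
13 | 2-(2,2-dibromoethenyl)-1,3-bis(tert-butyldimethylsilyloxy)benzene | BrC(Br)=Cc1c(O[Si](C)(C)C(C)(C)C)cccc1O[Si](C)(C)C(C)(C)C | intermediate
14 | lithium [2,6-bis(tert-butyldimethylsilyloxy)phenyl]acetylide | [Li]C#Cc1c(O[Si](C)(C)C(C)(C)C)cccc1O[Si](C)(C)C(C)(C)C | intermediate
15 | 2-ethynyl-1,3-bis(tert-butyldimethylsilyloxy)benzene | C#Cc1c(O[Si](C)(C)C(C)(C)C)cccc1O[Si](C)(C)C(C)(C)C | intermediate
16 | 6-{3-[2,6-bis(tert-butyldimethylsilyloxy)phenyl]prop-2-ynoyl}-5-methoxy-2,2-dimethyl-8-(3-methylbut-2-en-1-yl)-2H-chromen-7-yl acetate (acetoxy ynone) | COc1c(C(=O)C#Cc3c(O[Si](C)(C)C(C)(C)C)cccc3O[Si](C)(C)C(C)(C)C)c(OC(C)=O)c(CC=C(C)C)c2OC(C)(C)C=Cc12 | intermediate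
17 | 3-[2,6-bis(tert-butyldimethylsilyloxy)phenyl]-1-[7-hydroxy-5-methoxy-2,2-dimethyl-8-(3-methylbut-2-en-1-yl)-2H-chromen-6-yl]prop-2-yn-1-one (hydroxy ynone) | COc1c(C(=O)C#Cc3c(O[Si](C)(C)C(C)(C)C)cccc3O[Si](C)(C)C(C)(C)C)c(O)c(CC=C(C)C)c2OC(C)(C)C=Cc12 | intermediate
18 | 8-[2,6-bis(tert-butyldimethylsilyloxy)phenyl]-5-methoxy-2,2-dimethyl-10-(3-methylbut-2-en-1-yl)-2H,6H-pyrano[3,2-g]chromen-6-one (bis-silyl flavone) | O=C1C=C(c2c(O[Si](C)(C)C(C)(C)C)cccc2O[Si](C)(C)C(C)(C)C)Oc2c1c(OC)c1c(c2CC=C(C)C)OC(C)(C)C=C1 | intermediate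
19 | (2R)-flavanone 4-enol diethoxy(methyl)silyl ether of 18 (enol silane; 2'- and 6'-OTBS retained) | CCO[Si](C)(OCC)OC1=C[C@H](c2c(O[Si](C)(C)C(C)(C)C)cccc2O[Si](C)(C)C(C)(C)C)Oc2c1c(OC)c1c(c2CC=C(C)C)OC(C)(C)C=C1 | intermediate
20 | (8R)-8-[2,6-bis(tert-butyldimethylsilyloxy)phenyl]-5-methoxy-2,2-dimethyl-10-(3-methylbut-2-en-1-yl)-7,8-dihydro-2H,6H-pyrano[3,2-g]chromen-6-one ((2R)-bis-silyl flavanone) | O=C1C[C@H](c2c(O[Si](C)(C)C(C)(C)C)cccc2O[Si](C)(C)C(C)(C)C)Oc2c1c(OC)c1c(c2CC=C(C)C)OC(C)(C)C=C1 | intermediate
21 | (8R)-8-(2,6-dihydroxyphenyl)-5-methoxy-2,2-dimethyl-10-(3-methylbut-2-en-1-yl)-7,8-dihydro-2H,6H-pyrano[3,2-g]chromen-6-one ((2R)-2',6'-dihydroxyflavanone) | O=C1C[C@H](c2c(O)cccc2O)Oc2c1c(OC)c1c(c2CC=C(C)C)OC(C)(C)C=C1 | intermediate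
22 | CNP0170313.2: (2R,4R)-4,2'-epoxy-bridged flavan-4-ol hemiketal with 5-OMe, 6,7-fused 2,2-dimethyl-2H-pyran (oxygen on C7), 8-prenyl and 6'-OH | COc1c2c(c(CC=C(C)C)c3c1[C@@]1(O)C[C@@H](O3)c3c(O)cccc3O1)OC(C)(C)C=C2 | target

## Step count and risks

Total step count: 11. Longest linear sequence: 8 steps (steps 1–6, 10, 11 from 5-methoxyresorcinol); the ring B branch is steps 7–9.

Steps most likely to fail:

1. Step 11. The twisted 2',6'-bis(silyloxy)aryl ring places a silyloxy group over each face of C2, so hydride delivery may be slow or poorly face-selective. 1,2-Reduction of the carbonyl and loss of enantiopurity by ring opening during desilylation are further ways for it to go wrong. Fallback, setting out from 18: conjugate reduction with the smaller achiral hydride [(Ph3P)CuH]6 (toluene/THF, rt, NH4Cl work-up) should give the racemic bis-silyl flavanone F1. Preparative HPLC on an amylose tris(3,5-dimethylphenylcarbamate) phase would separate the (2R)-enantiomer, which is compound 20 (here isolated), from the (2S)-bis-silyl flavanone F2. The route is rejoined at 20, which is desilylated with TBAF/AcOH and closes through 21 to 22. This replaces asymmetric catalysis by resolution.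

2. Step 10. With a di-ortho-substituted aryl palladium species, direct (non-carbonylative) alkynylation may outrun CO insertion and lead on to benzofuran formation. The closure may also go 5-exo to the aurone, or the amine medium may strip silyl ethers from ring B. Fallback, setting out from chromenol 8: magnesium-mediated ortho-formylation (MgCl2, Et3N, paraformaldehyde, MeCN, reflux; Casnati–Skattebøl reaction) at the only free ring position should give the salicylaldehyde F3. Addition of F3 to excess lithium acetylide 14 (from 15 and n-BuLi, THF, −78 → 0 °C) gives the propargylic alcohol F4. Oxidation with MnO2 (CH2Cl2, rt) gives hydroxy ynone 17, here isolated, and Et2NH (EtOH, rt) closes it to 18, where the route is rejoined. This bypasses the iodide, the acetate and the palladium step.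

3. Step 5. The iodinating agent may attack the prenyl alkene with capture by the neighbouring phenol (iodoetherification), or the electron-rich chromene alkene, instead of substituting the ring. Fallback, setting out from 5, before any phenol or chromene alkene is present: a second directed lithiation (s-BuLi, TMEDA, THF, −78 °C) at the ring carbon between OMOM and OMe, quenched with I2 (1.0 equiv, −78 °C), should give the aryl iodide F5. Methanolysis (3 M aq. HCl, MeOH, 40 °C) gives the iodoresorcinol F6. Chromene annulation with 7 (ethylenediammonium diacetate, toluene, reflux) can only engage the hydroxyl remote from iodine, the one with a free ortho carbon, and should give 9, where the route is rejoined. The blocked ring also rules out a second annulation.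

Further compounds
F1 | step 11 | racemic 8-[2,6-bis(tert-butyldimethylsilyloxy)phenyl]-5-methoxy-2,2-dimethyl-10-(3-methylbut-2-en-1-yl)-7,8-dihydro-2H,6H-pyrano[3,2-g]chromen-6-one | O=C1CC(c2c(O[Si](C)(C)C(C)(C)C)cccc2O[Si](C)(C)C(C)(C)C)Oc2c1c(OC)c1c(c2CC=C(C)C)OC(C)(C)C=C1
F2 | step 11 | (8S)-8-[2,6-bis(tert-butyldimethylsilyloxy)phenyl]-5-methoxy-2,2-dimethyl-10-(3-methylbut-2-en-1-yl)-7,8-dihydro-2H,6H-pyrano[3,2-g]chromen-6-one | O=C1C[C@@H](c2c(O[Si](C)(C)C(C)(C)C)cccc2O[Si](C)(C)C(C)(C)C)Oc2c1c(OC)c1c(c2CC=C(C)C)OC(C)(C)C=C1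
F3 | step 10 | 7-hydroxy-5-methoxy-2,2-dimethyl-8-(3-methylbut-2-en-1-yl)-2H-chromene-6-carbaldehyde | COc1c(C=O)c(O)c(CC=C(C)C)c2OC(C)(C)C=Cc12
F4 | step 10 | racemic 6-{3-[2,6-bis(tert-butyldimethylsilyloxy)phenyl]-1-hydroxyprop-2-yn-1-yl}-5-methoxy-2,2-dimethyl-8-(3-methylbut-2-en-1-yl)-2H-chromen-7-ol | COc1c(C(O)C#Cc3c(O[Si](C)(C)C(C)(C)C)cccc3O[Si](C)(C)C(C)(C)C)c(O)c(CC=C(C)C)c2OC(C)(C)C=Cc12
F5 | step 5 | 2-iodo-1-methoxy-3,5-bis(methoxymethoxy)-4-(3-methylbut-2-en-1-yl)benzene | COCOc1cc(OC)c(I)c(OCOC)c1CC=C(C)C
F6 | step 5 | 4-iodo-5-methoxy-2-(3-methylbut-2-en-1-yl)benzene-1,3-diol | COc1cc(O)c(CC=C(C)C)c(O)c1I
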